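**Retrosynthetic overview**
- The target comes from global saponification of a diacetate methyl ester, which is cut at the aryl–C12 bond (Heck) into an aryl bromide and a tertiary vinyl carbinol.
- Key disconnection C9–C10: the carbinol carbon C10 is used as an α-oxygenated carbanion (lithiated (R)-but-3-en-2-yl carbamate, a reversed-polarity carbinol synthon) and joined to a primary alkylboronic ester. A 1,2-metalate shift and C–B oxidation then set the (10S) tertiary alcohol stereospecifically.
- The boronic ester is cut at C8–C9 (borylmethyl anion plus allylic chloride) and at C2=C3 (E-selective Wittig). The aldehyde comes from selective ozonolysis of geranyl chloride, which supplies the 6E alkene.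
- No ring is formed: the benzene ring is bought as methylhydroquinone and carried as its diacetate.

Assumption: the target is the (2E,6E,10S,11E) isomer exactly as drawn, and enantiopure (R)-but-3-en-2-ol, geranyl chloride and bis(pinacolboryl)methane are counted as purchasable.

**Route**

Step 1
Reactants: 1 methyl (triphenylphosphoranylidene)acetate; 2 5-bromo-2-methylpent-2-ene
Product: 4 methyl 6-methyl-2-(triphenylphosphoranylidene)hept-5-enoate, via phosphonium bromide 3 (not isolated)
Conditions: NaI (10 mol%), MeCN, reflux, 48 h; then aq. NaOH, CH2Cl2, rt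
Reagents that add atoms: none
Why: SN2 C-alkylation of the stabilised ylide (iodide-assisted) gives the phosphonium salt, which aqueous NaOH deprotonates to the α-substituted stabilised ylide; no stereocentre is formed.

Step 2
Reactants: 5 geranyl chloride, (2E)-1-chloro-3,7-dimethylocta-2,6-diene
Product: 6 (4E)-6-chloro-4-methylhex-4-enal
Conditions: O3 (1.0 equiv, Sudan Red 7B end-point), pyridine (3 equiv), CH2Cl2, −78 °C
Reagents that add atoms: ozone, [O-][O+]=O
Why: Chemoselective ozonolysis: electrophilic ozone attacks the remote trisubstituted alkene much faster than the one deactivated by the allylic chlorine, pyridine fragments the carbonyl oxide to the aldehyde without a reductive work-up, and the E-alkene is carried over unchanged.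

Step 3
Reactants: 6 (4E)-6-chloro-4-methylhex-4-enal; 4 methyl 6-methyl-2-(triphenylphosphoranylidene)hept-5-enoate
Product: 7 methyl (2E,6E)-8-chloro-6-methyl-2-(4-methylpent-3-en-1-yl)octa-2,6-dienoate
Conditions: CH2Cl2, rt to 40 °C, 24 h
Reagents that add atoms: none
Why: Wittig olefination with an α-branched ester-stabilised ylide puts the ester trans to the new chain (2E, usually better than 95:5) and is far faster than alkylation of the hindered ylide by the allylic chloride.

Step 4
Reactants: 7 methyl (2E,6E)-8-chloro-6-methyl-2-(4-methylpent-3-en-1-yl)octa-2,6-dienoate; 8 bis(4,4,5,5-tetramethyl-1,3,2-dioxaborolan-2-yl)methane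
Product: 10 methyl (2E,6E)-6-methyl-2-(4-methylpent-3-en-1-yl)-9-(4,4,5,5-tetramethyl-1,3,2-dioxaborolan-2-yl)nona-2,6-dienoate, via tert-butoxide boronate adduct 9 (not isolated)
Conditions: 8 (1.5 equiv), NaOtBu (1.4 equiv), THF, 0 °C, 15 min; then 7, 0 °C to rt
Reagents that add atoms: none
Why: Alkoxide-promoted deborylative alkylation of a geminal bis(boronate): tert-butoxide releases an α-boryl carbanion that displaces the primary allylic chloride by SN2 without allylic transposition, so both alkene geometries are kept.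

Step 5
Reactants: 11 (R)-but-3-en-2-ol
Product: 12 (R)-but-3-en-2-yl N,N-diisopropylcarbamate
Conditions: iPr2NCOCl, Et3N, CH2Cl2, reflux
Reagents that add atoms: N,N-diisopropylcarbamoyl chloride, CC(C)N(C(C)C)C(=O)Cl
Why: O-carbamoylation (acyl substitution at the carbamoyl chloride) installs the Hoppe carbamate without touching the C–O stereocentre.

Step 6
Reactants: 12 (R)-but-3-en-2-yl N,N-diisopropylcarbamate; 10 methyl (2E,6E)-6-methyl-2-(4-methylpent-3-en-1-yl)-9-(4,4,5,5-tetramethyl-1,3,2-dioxaborolan-2-yl)nona-2,6-dienoate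
Product: 16 methyl (2E,6E,10S)-10-hydroxy-6,10-dimethyl-2-(4-methylpent-3-en-1-yl)dodeca-2,6,11-trienoate, via lithiated carbamate 13 (not isolated), via boronate complex 14 (not isolated), via tertiary allylic boronic ester 15 (not isolated)
Conditions: 12 (1.2 equiv), sBuLi (1.15 equiv), TMEDA, Et2O, −78 °C, 20 min; then 10 (1.0 equiv), −78 °C, 1 h, then rt; then 2 M NaOH, 30% H2O2, THF, 0 °C
Reagents that add atoms: hydrogen peroxide, OO
Why: Hoppe–Aggarwal lithiation–borylation: carbamate-directed deprotonation (retention) turns the carbinol carbon into an α-oxygenated carbanion that binds boron at the same carbon (lithium-directed, retention), the alkyl group then migrates anti to the leaving carbamate (1,2-metalate shift, inversion at carbon) and oxidation replaces boron by hydroxyl with retention, so (R)-12 gives the (10S) tertiary alcohol.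

Step 7
Reactants: 17 2-methylbenzene-1,4-diol
Product: 18 2-bromo-5-methylbenzene-1,4-diol
Conditions: Br2 (1.0 equiv), CHCl3/Et2O, 0 °C
Reagents that add atoms: bromine, BrBr
Why: Electrophilic aromatic bromination at the most activated free position, ortho to a hydroxyl and para to the methyl group.

Step 8
Reactants: 18 2-bromo-5-methylbenzene-1,4-diol
Product: 19 2-bromo-5-methyl-1,4-phenylene diacetate
Conditions: Ac2O, pyridine, DMAP (cat.), rt
Reagents that add atoms: acetic anhydride, CC(=O)OC(C)=O
Why: DMAP-catalysed O-acetylation (nucleophilic acyl substitution) protects the oxidation-prone hydroquinone as base-labile esters.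

Step 9
Reactants: 16 methyl (2E,6E,10S)-10-hydroxy-6,10-dimethyl-2-(4-methylpent-3-en-1-yl)dodeca-2,6,11-trienoate; 19 2-bromo-5-methyl-1,4-phenylene diacetate
Product: 20 methyl (2E,6E,10S,11E)-12-[2,5-bis(acetyloxy)-4-methylphenyl]-10-hydroxy-6,10-dimethyl-2-(4-methylpent-3-en-1-yl)dodeca-2,6,11-trienoate
Conditions: Pd(OAc)2 (5 mol%), P(o-tol)3 (12 mol%), Et3N, DMF, 90 °C
Reagents that add atoms: none
Why: Mizoroki–Heck arylation: the arylpalladium bromide formed by oxidative addition to zerovalent palladium inserts only into the monosubstituted alkene, and because the carbinol carbon carries no hydrogen, syn β-hydride elimination must give the conjugated (11E)-styrene while the quaternary stereocentre is untouched.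

Step 10
Reactants: 20 methyl (2E,6E,10S,11E)-12-[2,5-bis(acetyloxy)-4-methylphenyl]-10-hydroxy-6,10-dimethyl-2-(4-methylpent-3-en-1-yl)dodeca-2,6,11-trienoate
Product: 21 (2E,6E,10S,11E)-12-(2,5-dihydroxy-4-methylphenyl)-10-hydroxy-6,10-dimethyl-2-(4-methylpent-3-en-1-yl)dodeca-2,6,11-trienoic acid
Conditions: LiOH·H2O (8 equiv), THF/MeOH/H2O (degassed, Ar), 40 °C; then 1 M H3PO4 to pH 5, 0 °C
Reagents that add atoms: lithium hydroxide, [Li+].[OH-]
Why: Saponification (acyl–oxygen cleavage by hydroxide) removes the two aryl acetates and the methyl ester in one operation under oxygen-free, non-acidic conditions that leave the acid-sensitive tertiary allylic alcohol and its stereocentre intact.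

**Compound list**

1 | methyl (triphenylphosphoranylidene)acetate | COC(=O)C=P(c1ccccc1)(c1ccccc1)c1ccccc1 | starting material
2 | 5-bromo-2-methylpent-2-ene | CC(C)=CCCBr | starting material
3 | (1-methoxy-6-methyl-1-oxohept-5-en-2-yl)triphenylphosphonium bromide (racemic, not isolated) | COC(=O)C(CCC=C(C)C)[P+](c1ccccc1)(c1ccccc1)c1ccccc1.[Br-] | intermediate
4 | methyl 6-methyl-2-(triphenylphosphoranylidene)hept-5-enoate | COC(=O)C(CCC=C(C)C)=P(c1ccccc1)(c1ccccc1)c1ccccc1 | intermediate
5 | geranyl chloride, (2E)-1-chloro-3,7-dimethylocta-2,6-diene | CC(C)=CCC/C(C)=C/CCl | starting material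
6 | (4E)-6-chloro-4-methylhex-4-enal | O=CCC/C(C)=C/CCl | intermediate
7 | methyl (2E,6E)-8-chloro-6-methyl-2-(4-methylpent-3-en-1-yl)octa-2,6-dienoate | CC(C)=CCC/C(=C\CC/C(C)=C/CCl)C(=O)OC | intermediate
8 | bis(4,4,5,5-tetramethyl-1,3,2-dioxaborolan-2-yl)methane | C(B1OC(C)(C)C(C)(C)O1)B1OC(C)(C)C(C)(C)O1 | starting material
9 | sodium tert-butoxide adduct of 8, tert-butoxy[(pinacolboryl)methyl]pinacolborate (not isolated) | [Na+].CC(C)(C)O[B-]1(CB2OC(C)(C)C(C)(C)O2)OC(C)(C)C(C)(C)O1 | intermediate
10 | methyl (2E,6E)-6-methyl-2-(4-methylpent-3-en-1-yl)-9-(4,4,5,5-tetramethyl-1,3,2-dioxaborolan-2-yl)nona-2,6-dienoate | CC(C)=CCC/C(=C\CC/C(C)=C/CCB1OC(C)(C)C(C)(C)O1)C(=O)OC | intermediate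
11 | (R)-but-3-en-2-ol | C[C@@H](O)C=C | starting material
12 | (R)-but-3-en-2-yl N,N-diisopropylcarbamate | C[C@@H](OC(=O)N(C(C)C)C(C)C)C=C | intermediate
13 | (R)-2-lithiobut-3-en-2-yl N,N-diisopropylcarbamate (not isolated) | C[C@@]([Li])(OC(=O)N(C(C)C)C(C)C)C=C | intermediate
14 | lithium boronate complex of 13 and 10, boron on the carbamate-bearing carbon (R) (not isolated) | [Li+].CC(C)=CCC/C(=C\CC/C(C)=C/CC[B-]1(OC(C)(C)C(C)(C)O1)[C@](C)(OC(=O)N(C(C)C)C(C)C)C=C)C(=O)OC | intermediate
15 | methyl (2E,6E,10R)-6,10-dimethyl-2-(4-methylpent-3-en-1-yl)-10-(4,4,5,5-tetramethyl-1,3,2-dioxaborolan-2-yl)dodeca-2,6,11-trienoate (not isolated) | CC(C)=CCC/C(=C\CC/C(C)=C/CC[C@](C)(B1OC(C)(C)C(C)(C)O1)C=C)C(=O)OC | intermediate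
16 | methyl (2E,6E,10S)-10-hydroxy-6,10-dimethyl-2-(4-methylpent-3-en-1-yl)dodeca-2,6,11-trienoate | CC(C)=CCC/C(=C\CC/C(C)=C/CC[C@](C)(O)C=C)C(=O)OC | intermediate
17 | 2-methylbenzene-1,4-diol | Cc1cc(O)ccc1O | starting material
18 | 2-bromo-5-methylbenzene-1,4-diol | Cc1cc(O)c(Br)cc1O | intermediate
19 | 2-bromo-5-methyl-1,4-phenylene diacetate | CC(=O)Oc1cc(C)c(OC(C)=O)cc1Br | intermediate
20 | methyl (2E,6E,10S,11E)-12-[2,5-bis(acetyloxy)-4-methylphenyl]-10-hydroxy-6,10-dimethyl-2-(4-methylpent-3-en-1-yl)dodeca-2,6,11-trienoate | CC(C)=CCC/C(=C\CC/C(C)=C/CC[C@](C)(O)/C=C/c1cc(OC(C)=O)c(C)cc1OC(C)=O)C(=O)OC | intermediate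
21 | (2E,6E,10S,11E)-12-(2,5-dihydroxy-4-methylphenyl)-10-hydroxy-6,10-dimethyl-2-(4-methylpent-3-en-1-yl)dodeca-2,6,11-trienoic acid | CC(C)=CCC/C(=C\CC/C(C)=C/CC[C@](C)(O)/C=C/c1cc(O)c(C)cc1O)C(=O)O | target

**Step count and risks**

Total step count: 10. Longest linear sequence: 6 steps from geranyl chloride (steps 2, 3, 4, 6, 9, 10).

Steps most likely to fail:

1. Step 6. Boron may be captured at the unsubstituted remote terminus of the allyl anion, the lithiated carbamate may partly racemise, or the organolithium may attack the ester of 10. The fallback sets out from 10 and comes back at 16. Commercial (R)-4-(trimethylsilyl)but-3-yn-2-ol is carbamoylated (iPr2NCOCl, Et3N) to (R)-4-(trimethylsilyl)but-3-yn-2-yl N,N-diisopropylcarbamate F1. Its lithiation (sBuLi, TMEDA, Et2O, −78 °C, short contact time), borylation with 10 and 1,2-shift give the tertiary propargylic boronic ester methyl (2E,6E,10R)-6,10-dimethyl-2-(4-methylpent-3-en-1-yl)-10-(4,4,5,5-tetramethyl-1,3,2-dioxaborolan-2-yl)-12-(trimethylsilyl)dodeca-2,6-dien-11-ynoate F2; here the silyl-capped alkyne blocks the remote terminus and forces borylation onto the carbinol carbon. NaOH/H2O2 in THF/MeOH oxidises the C–B bond and removes the alkynyl silane to give methyl (2E,6E,10S)-10-hydroxy-6,10-dimethyl-2-(4-methylpent-3-en-1-yl)dodeca-2,6-dien-11-ynoate F3. Hydrogen over Pd/CaCO3 poisoned with Pb(OAc)2 (quinoline) reduces only the terminal alkyne to the vinyl group of 16.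

2. Step 4. Free tert-butoxide may eliminate or substitute the allylic chloride, transesterify the ester, or the α-boryl carbanion may add to the enoate. The fallback sets out from 7 and comes back at 10. Pd2(dba)3-catalysed borylation of the allylic chloride with B2pin2 (toluene, 50 °C) gives the linear allylboronate methyl (2E,6E)-6-methyl-2-(4-methylpent-3-en-1-yl)-8-(4,4,5,5-tetramethyl-1,3,2-dioxaborolan-2-yl)octa-2,6-dienoate F4. Matteson homologation (ClCH2I, n-BuLi added last, THF, −78 °C to rt) then inserts the methylene group by a 1,2-boronate shift to give 10, with no free alkoxide and no carbanion alkylation.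

3. Step 2. Over-ozonolysis of the second alkene or N-alkylation of pyridine by the allylic chloride would erode the yield. The fallback sets out from 5 and comes back at 6. mCPBA (1.0 equiv, NaHCO3, CH2Cl2, 0 °C) epoxidises only the remote electron-rich alkene to give racemic 3-[(3E)-5-chloro-3-methylpent-3-en-1-yl]-2,2-dimethyloxirane F5, and H5IO6 (THF/Et2O, 0 °C) cleaves the epoxide to 6.

**Further compounds**

F1 | step 6 | (R)-4-(trimethylsilyl)but-3-yn-2-yl N,N-diisopropylcarbamate | C[C@@H](OC(=O)N(C(C)C)C(C)C)C#C[Si](C)(C)C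
F2 | step 6 | methyl (2E,6E,10R)-6,10-dimethyl-2-(4-methylpent-3-en-1-yl)-10-(4,4,5,5-tetramethyl-1,3,2-dioxaborolan-2-yl)-12-(trimethylsilyl)dodeca-2,6-dien-11-ynoate | CC(C)=CCC/C(=C\CC/C(C)=C/CC[C@](C)(B1OC(C)(C)C(C)(C)O1)C#C[Si](C)(C)C)C(=O)OC
F3 | step 6 | methyl (2E,6E,10S)-10-hydroxy-6,10-dimethyl-2-(4-methylpent-3-en-1-yl)dodeca-2,6-dien-11-ynoate | CC(C)=CCC/C(=C\CC/C(C)=C/CC[C@](C)(O)C#C)C(=O)OC
F4 | step 4 | methyl (2E,6E)-6-methyl-2-(4-methylpent-3-en-1-yl)-8-(4,4,5,5-tetramethyl-1,3,2-dioxaborolan-2-yl)octa-2,6-dienoate | CC(C)=CCC/C(=C\CC/C(C)=C/CB1OC(C)(C)C(C)(C)O1)C(=O)OC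
F5 | step 2 | 3-[(3E)-5-chloro-3-methylpent-3-en-1-yl]-2,2-dimethyloxirane (racemic) | CC1(C)OC1CC/C(C)=C/CCl
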